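**Retrosynthetic overview**
1. The oxirane (C8–C9, α face), the C7 carbinol and the C6 4-hydroxybenzoate come last, on a cyclohept-8-en-7-one that is unveiled when a C6–O–C9 oxygen bridge is opened by E1cB elimination from a C7 enolate.
2. The cyclopentane (C1–C5) is annulated on the bridged seven-membered ring: exo vinyl-cuprate addition at C1, rhodium hydroacylation closing C3–C4, isopropylcerium addition at C4.
3. Key disconnection: C5–C6 and C9–C10, a (4+3) cycloaddition (carbenoid cyclopropanation/Cope rearrangement) that dearomatises 3-methylfuran (C6–C7–C8–C9 plus its ring oxygen) with the rhodium vinylcarbenoid of methyl 2-diazo-3-methylbut-3-enoate (C5, C1 with its methyl, C10; ester carbon = C4).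
4. Enabling feature: in the seven-membered ring C6 and C9 both carry oxygen on the same (α) face, C8 carries a methyl group and C7 an oxygen, so the segment C6–C9 is a 2,5-bridged 3-methylfuran, while C10–C1(CH3)–C5 is an isopropenylcarbene.
5. Ring order: seven-membered carbocycle first (as an 8-oxabicyclo[3.2.1]octadiene with temporary oxane and dihydrofuran rings), cyclopentane second, oxygen bridge opened, oxirane last.

Key step: step 2

Remark (numbering): daucane locants are used throughout: C1 = ring-fusion carbon with methyl, C2, C3, C4 = isopropyl carbinol, C5 = ring-fusion CH, C6 = ester carbon, C7 = carbinol CH, C8/C9 = oxirane carbons, C10 = CH2; α is the face of the C6 and oxirane oxygens, β the face of the C1 methyl group.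
Assumption: Rh2(S-DOSP)4 is taken to give the (1S,5S) cycloadduct of step 2; should the sense of induction be opposite, Rh2(R-DOSP)4 is used.
Assumption: the silyl-protected 4-hydroxybenzoic acid used in step 10 is taken as a catalogue compound.

**Step 1**
Reactants: 1 methyl 3-methylbut-3-enoate
Product: 2 methyl 2-diazo-3-methylbut-3-enoate
Conditions: 4-acetamidobenzenesulfonyl azide, DBU, MeCN, 0 °C; used at once
Reagents that add atoms: 4-acetamidobenzenesulfonyl azide, CC(=O)Nc1ccc(cc1)S(=O)(=O)N=[N+]=[N-]
Why: Regitz diazo transfer to the methylene activated by both the ester and the vinyl group should give the vinyldiazoacetate, which is kept cold and used directly because such compounds cyclise slowly to pyrazoles; no stereocentre is formed.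

**Step 2**
Reactants: 2 methyl 2-diazo-3-methylbut-3-enoate; 3 3-methylfuran
Product: 5 methyl (1S,5S)-3,6-dimethyl-8-oxabicyclo[3.2.1]octa-2,6-diene-2-carboxylate, via divinylcyclopropane 4 (not isolated)
Conditions: Rh2(S-DOSP)4 (1 mol %), 3 (5 equiv), hexanes, slow addition of 2, −40 → 25 °C
Reagents that add atoms: none
Why: The dirhodium tetracarboxylate converts 2 into a donor/acceptor vinylcarbenoid that cyclopropanates the unsubstituted C4=C5 enol ether bond of 3 (furan locants) with the isopropenyl group endo, and the cis-divinylcyclopropane 4 undergoes a Cope rearrangement through a boat transition state at or below room temperature, so that C5–C6 (cyclopropanation) and C9–C10 ([3,3] shift) are made in one operation; the closest known reaction type is the rhodium-catalysed tandem cyclopropanation/Cope (formal (4+3)) reaction of vinyldiazoacetates with furans. The cyclopropane closes by asynchronous (2+1) carbenoid addition and is opened again; the seven-membered carbocycle, and with it the oxane ring of the oxabicycle, closes by the suprafacial [3,3]-sigmatropic ring expansion. The new stereocentres C6 and C9 are the bridgeheads, so their relative configuration is fixed by the oxygen bridge and their absolute configuration is set in the cyclopropanation by the chiral prolinate ligands. The step needs site selectivity for the C4=C5 bond over the methyl-bearing C2=C3 bond, which the steric demand of the ligand-encumbered carbenoid towards a trisubstituted alkene should secure, and cyclopropanation instead of zwitterionic ring opening of the furan, which the non-polar solvent favours. The product then carries the methyl groups on C1 and C8, the ester carbon C4 on C5, and one oxygen atom on the α face of both C6 and C9.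

**Step 3**
Reactants: 5 methyl (1S,5S)-3,6-dimethyl-8-oxabicyclo[3.2.1]octa-2,6-diene-2-carboxylate
Product: 6 [(1S,5S)-3,6-dimethyl-8-oxabicyclo[3.2.1]octa-2,6-dien-2-yl]methanol
Conditions: iBu2AlH (2.5 equiv), CH2Cl2, −78 °C; aqueous potassium sodium tartrate
Reagents that add atoms: none
Why: 1,2-Reduction of a conjugated ester by the aluminium hydride should give the allylic alcohol and leave both alkenes and the bridgehead ethers untouched; no stereocentre is formed.

**Step 4**
Reactants: 6 [(1S,5S)-3,6-dimethyl-8-oxabicyclo[3.2.1]octa-2,6-dien-2-yl]methanol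
Product: 7 (1S,5S)-3,6-dimethyl-8-oxabicyclo[3.2.1]octa-2,6-diene-2-carbaldehyde
Conditions: MnO2 (excess), CH2Cl2, 25 °C
Reagents that add atoms: none
Why: Allylic oxidation with MnO2 should stop cleanly at the enal, which is a far better conjugate acceptor than the tetrasubstituted enoate 5; no stereocentre is formed.

**Step 5**
Reactants: 7 (1S,5S)-3,6-dimethyl-8-oxabicyclo[3.2.1]octa-2,6-diene-2-carbaldehyde
Product: 9 3-ethenyl-3,6-dimethyl-8-oxabicyclo[3.2.1]oct-6-ene-2-carbaldehyde (1β-methyl, 1α-vinyl, 5β-formyl, 5α-H), via silyl enol ether 8 (not isolated)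
Conditions: vinylmagnesium bromide, CuBr·SMe2 (10 mol %), Me3SiCl, HMPA, THF, −78 °C; then 1 M HCl, THF, 0 °C
Reagents that add atoms: vinylmagnesium bromide, C=C[Mg]Br; chlorotrimethylsilane, C[Si](C)(C)Cl (silicon remains only in 8)
Why: Copper-catalysed, chlorosilane-accelerated conjugate addition to the β,β-disubstituted enal should deliver the vinyl group to C1 from the exo (α) face on the side of the oxygen bridge, the endo face being screened by the C7=C8 bridge, which sets the quaternary centre with the methyl β; silyl trapping keeps the enolate from expelling the C6–O bridge bond, and acid hydrolysis of 8 protonates C5 from the α face, anti to the adjacent axial methyl, to give 5α-H.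

**Step 6**
Reactants: 9 3-ethenyl-3,6-dimethyl-8-oxabicyclo[3.2.1]oct-6-ene-2-carbaldehyde
Product: 10 tricyclic ketone (trans-fused cyclopentan-4-one on the 6α,9α-oxygen-bridged cyclohept-7-ene; 1β-methyl, 5α-H)
Conditions: [Rh(nbd)(dppe)]BF4 (5 mol %, activated with H2), acetone, 25 °C
Reagents that add atoms: none
Why: Intramolecular hydroacylation of a 4-pentenal by cationic monovalent rhodium (C–H oxidative addition, hydrometalation of the vinyl group, reductive elimination) should close C3–C4 to the cyclopentanone under neutral conditions that leave the epimerisable, elimination-prone C5 untouched, with the quaternary C1 and the β-oxygen of the bridge favouring cyclisation over decarbonylation; no stereocentre is formed.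

**Step 7**
Reactants: 10 tricyclic ketone
Product: 11 6α,9α-epoxydauc-7-en-4β-ol
Conditions: isopropylmagnesium chloride, CeCl3 (anhydrous), THF, −78 °C; aqueous NH4Cl
Reagents that add atoms: isopropylmagnesium chloride, CC(C)[Mg]Cl
Why: The weakly basic organocerium reagent should add to the hindered ketone without enolising C5 (which would expel the C6–O bridge), and it approaches C4 from the face of H5, anti to the angular 1β-methyl group and to the C6–C7 bridge bond, so that the hydroxyl ends up β (cis to the C1 methyl) and the isopropyl group α.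

**Step 8**
Reactants: 11 6α,9α-epoxydauc-7-en-4β-ol
Product: 13 exocyclic enone (4β-hydroxy-6α,9α-oxygen-bridged 7-ketone with a methylidene group at C8), via allylic hydroperoxide 12 (not isolated)
Conditions: O2, tetraphenylporphyrin (cat.), visible light, CH2Cl2, 0 °C; then Ac2O, pyridine, 0 → 25 °C
Reagents that add atoms: dioxygen, O=O
Why: The Schenck ene reaction of singlet oxygen should put oxygen on C7 from the exo (α) face with transfer of a hydrogen of the C8 methyl group (the bridgehead C–H bonds cannot be delivered), and Kornblum–DeLaMare-type dehydration of the acetylated hydroperoxide gives the ketone; C8 stays sp2 throughout, which avoids the compression between an endo C8 methyl and the axial C1 methyl that an exo addition across C7=C8 would create, and the C7 stereocentre of 12 is transient.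

**Step 9**
Reactants: 13 exocyclic enone
Product: 14 4β,6α-dihydroxydauc-8-en-7-one
Conditions: LiBH(sBu)3 (1.2 equiv), THF, −78 → −20 °C; AcOH quench at −78 °C
Reagents that add atoms: none
Why: 1,4-Reduction of the unhindered methylidene ketone by the bulky trialkylborohydride should give the C7 enolate (C7=C8, with the C8 methyl restored), which expels the C9–O bridge bond by E1cB elimination, driven by strain release and conjugation; this unveils C8=C9 and the 6α-hydroxyl with its configuration unchanged, and the bridgehead C6 cannot enolise.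

**Step 10**
Reactants: 14 4β,6α-dihydroxydauc-8-en-7-one; 15 4-(tert-butyldimethylsilyloxy)benzoic acid
Product: 16 4β-hydroxy-7-oxodauc-8-en-6α-yl 4-(tert-butyldimethylsilyloxy)benzoate
Conditions: DCC, DMAP (cat.), CH2Cl2, 0 → 25 °C
Reagents that add atoms: none
Why: Steglich esterification should acylate only the secondary 6α-hydroxyl, because the C4 hydroxyl is tertiary and the second secondary oxygen is still masked as the C7 ketone; no stereocentre is touched.

**Step 11**
Reactants: 16 4β-hydroxy-7-oxodauc-8-en-6α-yl 4-(tert-butyldimethylsilyloxy)benzoate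
Product: 17 4β,7β-dihydroxydauc-8-en-6α-yl 4-(tert-butyldimethylsilyloxy)benzoate
Conditions: NaBH4, CeCl3·7H2O, MeOH, −78 °C
Reagents that add atoms: none
Why: Luche 1,2-reduction of the enone should deliver hydride pseudo-axially from the α face, anti to the pseudo-axial H6, which places the new hydroxyl β and pseudo-equatorial, trans to the 6α-ester; the ester and the aryl silyl ether survive the cold, short reaction.

**Step 12**
Reactants: 17 4β,7β-dihydroxydauc-8-en-6α-yl 4-(tert-butyldimethylsilyloxy)benzoate
Product: 18 4β-hydroxy-7β-(triethylsilyloxy)dauc-8-en-6α-yl 4-(tert-butyldimethylsilyloxy)benzoate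
Conditions: Et3SiCl, imidazole, DMF, 0 °C
Reagents that add atoms: chlorotriethylsilane, CC[Si](Cl)(CC)CC
Why: Silylation of the secondary allylic alcohol under mild conditions (no acyl migration) leaves the tertiary C4 hydroxyl free, removes the hydrogen-bond directing effect of the 7β-hydroxyl and adds bulk on the β face for the next step.

**Step 13**
Reactants: 18 4β-hydroxy-7β-(triethylsilyloxy)dauc-8-en-6α-yl 4-(tert-butyldimethylsilyloxy)benzoate
Product: 19 8α,9α-epoxy-4β-hydroxy-7β-(triethylsilyloxy)daucan-6α-yl 4-(tert-butyldimethylsilyloxy)benzoate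
Conditions: mCPBA, NaHCO3, CH2Cl2, 0 °C
Reagents that add atoms: 3-chloroperoxybenzoic acid, OOC(=O)c1cccc(Cl)c1
Why: Prilezhaev epoxidation of the trisubstituted alkene should occur from the α face, anti to the allylic 7β-silyloxy group and to the 1β-methyl group that flank the two ends of the alkene on the β face, which sets C8 and C9.

**Step 14**
Reactants: 19 8α,9α-epoxy-4β-hydroxy-7β-(triethylsilyloxy)daucan-6α-yl 4-(tert-butyldimethylsilyloxy)benzoate
Product: 20 8α,9α-epoxy-4β,7β-dihydroxydaucan-6α-yl 4-hydroxybenzoate (CNP0290052.1)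
Conditions: Bu4NF, AcOH (1:1), THF, 0 °C
Reagents that add atoms: none
Why: Fluoride cleaves the triethylsilyl ether and the aryl silyl ether in one operation, and the acetic acid buffer keeps the medium near neutral so that Payne rearrangement of the epoxy alcohol and 6→7 acyl migration are suppressed.

**Compound list**
1 | methyl 3-methylbut-3-enoate | COC(=O)CC(C)=C | starting material
2 | methyl 2-diazo-3-methylbut-3-enoate | COC(=O)C(=[N+]=[N-])C(C)=C | intermediate
3 | 3-methylfuran | Cc1ccoc1 | starting material
4 | methyl 4-methyl-6-(prop-1-en-2-yl)-2-oxabicyclo[3.1.0]hex-3-ene-6-carboxylate (isopropenyl endo, cis to the dihydrofuran ring) | COC(=O)[C@]1(C(C)=C)[C@H]2OC=C(C)[C@@H]12 | intermediate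
5 | methyl (1S,5S)-3,6-dimethyl-8-oxabicyclo[3.2.1]octa-2,6-diene-2-carboxylate | COC(=O)C1=C(C)C[C@@H]2O[C@H]1C=C2C | intermediate
6 | [(1S,5S)-3,6-dimethyl-8-oxabicyclo[3.2.1]octa-2,6-dien-2-yl]methanol | OCC1=C(C)C[C@@H]2O[C@H]1C=C2C | intermediate
7 | (1S,5S)-3,6-dimethyl-8-oxabicyclo[3.2.1]octa-2,6-diene-2-carbaldehyde | O=CC1=C(C)C[C@@H]2O[C@H]1C=C2C | intermediate
8 | trimethylsilyl enol ether of 9 (C5=C4H–OSiMe3; 1β-methyl, 1α-vinyl) | C[Si](C)(C)OC=C1[C@](C)(C=C)C[C@@H]2O[C@H]1C=C2C | intermediate
9 | 3-ethenyl-3,6-dimethyl-8-oxabicyclo[3.2.1]oct-6-ene-2-carbaldehyde (1β-methyl, 1α-vinyl, 5β-formyl, 5α-H) | O=C[C@H]1[C@](C)(C=C)C[C@@H]2O[C@H]1C=C2C | intermediate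
10 | tricyclic ketone: trans-fused cyclopentan-4-one on the 6α,9α-oxygen-bridged cyclohept-7-ene (1β-methyl, 5α-H) | O=C1CC[C@]2(C)C[C@@H]3O[C@@H](C=C3C)[C@H]21 | intermediate
11 | 6α,9α-epoxydauc-7-en-4β-ol | CC(C)[C@]1(O)CC[C@]2(C)C[C@@H]3O[C@@H](C=C3C)[C@H]21 | intermediate
12 | 7α-hydroperoxide with C8 methylidene (4β-hydroxy, 6α,9α-oxygen bridge) | CC(C)[C@]1(O)CC[C@]2(C)C[C@@H]3O[C@@H]([C@@H](OO)C3=C)[C@H]21 | intermediate
13 | exocyclic enone: 4β-hydroxy-6α,9α-oxygen-bridged 7-ketone with C8 methylidene | CC(C)[C@]1(O)CC[C@]2(C)C[C@@H]3O[C@@H](C(=O)C3=C)[C@H]21 | intermediate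
14 | 4β,6α-dihydroxydauc-8-en-7-one | CC(C)[C@]1(O)CC[C@]2(C)CC=C(C)C(=O)[C@H](O)[C@H]21 | intermediate
15 | 4-(tert-butyldimethylsilyloxy)benzoic acid | CC(C)(C)[Si](C)(C)Oc1ccc(cc1)C(O)=O | starting material
16 | 4β-hydroxy-7-oxodauc-8-en-6α-yl 4-(tert-butyldimethylsilyloxy)benzoate | CC(C)[C@]1(O)CC[C@]2(C)CC=C(C)C(=O)[C@H](OC(=O)c3ccc(O[Si](C)(C)C(C)(C)C)cc3)[C@H]21 | intermediate
17 | 4β,7β-dihydroxydauc-8-en-6α-yl 4-(tert-butyldimethylsilyloxy)benzoate | CC(C)[C@]1(O)CC[C@]2(C)CC=C(C)[C@@H](O)[C@H](OC(=O)c3ccc(O[Si](C)(C)C(C)(C)C)cc3)[C@H]21 | intermediate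
18 | 4β-hydroxy-7β-(triethylsilyloxy)dauc-8-en-6α-yl 4-(tert-butyldimethylsilyloxy)benzoate | CC(C)[C@]1(O)CC[C@]2(C)CC=C(C)[C@@H](O[Si](CC)(CC)CC)[C@H](OC(=O)c3ccc(O[Si](C)(C)C(C)(C)C)cc3)[C@H]21 | intermediate
19 | 8α,9α-epoxy-4β-hydroxy-7β-(triethylsilyloxy)daucan-6α-yl 4-(tert-butyldimethylsilyloxy)benzoate | CC(C)[C@]1(O)CC[C@]2(C)C[C@@H]3O[C@]3(C)[C@@H](O[Si](CC)(CC)CC)[C@H](OC(=O)c3ccc(O[Si](C)(C)C(C)(C)C)cc3)[C@H]21 | intermediate
20 | 8α,9α-epoxy-4β,7β-dihydroxydaucan-6α-yl 4-hydroxybenzoate (CNP0290052.1) | CC(C)[C@]1(O)CC[C@]2(C)C[C@@H]3O[C@]3(C)[C@@H](O)[C@H](OC(=O)c3ccc(O)cc3)[C@H]21 | target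

**Step count**
Total: 14 steps. Longest linear sequence: 14 steps (1 → 20); 3 and 15 are purchased.

**Steps most likely to fail, with fallbacks**

Step 2. The carbenoid may attack the electronically richer, methyl-bearing C2=C3 bond of the furan, which would put the ring methyl next to C6 instead of C9. The fallback sets out from 2 and returns at 5. The same dirhodium-catalysed (4+3) reaction is run with 3-bromofuran, whose halogen deactivates and shields its own double bond so that cyclopropanation is steered to the unsubstituted enol ether bond. This should give methyl (1S,5S)-6-bromo-3-methyl-8-oxabicyclo[3.2.1]octa-2,6-diene-2-carboxylate F1. Negishi coupling of the vinyl bromide (MeZnCl, Pd(PPh3)4 as zerovalent palladium catalyst, THF, 50 °C) then installs the C8 methyl group and gives 5.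

Step 6. Decarbonylation of the acyl-rhodium hydride may outrun insertion of the vinyl group, because closing the trans-fused five-membered ring is strained. The fallback sets out from 9 and returns at 10. Non-basic addition of vinylmagnesium bromide/CeCl3 (THF, −78 °C) to the aldehyde gives the divinyl carbinol F2 as a mixture of C4 epimers. Ring-closing metathesis (second-generation Grubbs catalyst, RuCl2(=CHPh)(H2IMes)(PCy3), CH2Cl2, 40 °C) closes C2=C3 to the cyclopentenol F3. Dess–Martin oxidation gives the cyclopentenone F4, and conjugate reduction with [CuH(PPh3)]6 (benzene, 25 °C) gives 10.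

Step 11. Hydride delivery to C7 may occur with poor facial selectivity, or from the β face, away from the bulky 6α-ester, which would give the 7α-alcohol. The fallback sets out from 14 and returns at 18, with the order of reduction and acylation reversed. The free 6α-hydroxyl of 14 is used for hydroxyl-directed reduction with Me4NBH(OAc)3 (AcOH/MeCN, −20 °C): the alkoxyborohydride formed at O6 delivers hydride intramolecularly to the α face of C7 and should give the 6α,7β-diol, 4β,6α,7β-trihydroxydauc-8-ene F5. Selective silylation of the more accessible allylic 7β-hydroxyl (Et3SiCl 1.05 equiv, imidazole, DMF, −20 °C) gives the 7β-triethylsilyl ether F6. Steglich esterification of the remaining 6α-hydroxyl with 15 (DCC, DMAP, CH2Cl2) gives 18.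

**Further compounds**
F1 | step 2 | methyl (1S,5S)-6-bromo-3-methyl-8-oxabicyclo[3.2.1]octa-2,6-diene-2-carboxylate | COC(=O)C1=C(C)C[C@@H]2O[C@H]1C=C2Br
F2 | step 6 | divinyl carbinol: 1-(3-ethenyl-3,6-dimethyl-8-oxabicyclo[3.2.1]oct-6-en-2-yl)prop-2-en-1-ol (C4 epimers; 1β-methyl, 5α-H) | C=CC(O)[C@H]1[C@](C)(C=C)C[C@@H]2O[C@H]1C=C2C
F3 | step 6 | tricyclic cyclopent-2-en-4-ol (C4 epimers) on the 6α,9α-oxygen-bridged cyclohept-7-ene | OC1C=C[C@]2(C)C[C@@H]3O[C@@H](C=C3C)[C@H]21
F4 | step 6 | tricyclic cyclopent-2-en-4-one on the 6α,9α-oxygen-bridged cyclohept-7-ene | O=C1C=C[C@]2(C)C[C@@H]3O[C@@H](C=C3C)[C@H]21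
F5 | step 11 | dauc-8-ene-4β,6α,7β-triol | CC(C)[C@]1(O)CC[C@]2(C)CC=C(C)[C@@H](O)[C@H](O)[C@H]21
F6 | step 11 | 7β-(triethylsilyloxy)dauc-8-ene-4β,6α-diol | CC(C)[C@]1(O)CC[C@]2(C)CC=C(C)[C@@H](O[Si](CC)(CC)CC)[C@H](O)[C@H]21
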